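**Retrosynthetic overview** (ring atoms: C1 carries the side chain, C2 is =CH, C3 is CH–OH, C4 is =CH, C5 is C–OMe, C6 is CH–OAc)
1. The only ring is opened at the C2–C3 bond: target 16 ⇐ acyclic (Z)-iodoalkene / (E)-β-methoxy enal 15; the ring is closed last, by an intramolecular Ni/Cr alkenyl–aldehyde coupling that also creates C3 and its free hydroxyl.
2. Enabling feature: carbinol C3 is bonded to alkenyl carbon C2, both ring alkenes (C1=C2, C4=C5) are cis-disposed within the chain C2=C1–C6–C5=C4–C3, and C6 sits between two substituted sp2 carbons (C1, C5), which holds its acetate pseudoaxial and relays C6 to C3 (trans).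
3. 15 ⇐ iodo tetronate 12: a temporary butenolide ring stores C3 at the acid level and locks the C4=C5 geometry; it is opened to the N-methoxy-N-methylamide, acetylated and reduced.
4. 12 ⇐ enal 7 + methyl propiolate 8 (zinc–ProPhenol alkynylation sets C6, then methoxide addition/lactonisation); 7 ⇐ alkyne 6 by silylformylation (CO becomes C6, silicon marks C2 with Z geometry).
5. 6 ⇐ (R)-epichlorohydrin 1 + decylmagnesium bromide 2 + acetylide (side-chain centre from the chiral pool); ring order: one carbocycle, formed in step 10.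

Key step: step 10

Assumption: (R,R)-ProPhenol is taken to deliver the alkynylzinc to the Re face of enal 7 (the sense of its reported alkynylations); if the sense is opposite, (S,S)-ProPhenol is used and nothing else changes.

**Step 1**
Reactants: 1 (R)-epichlorohydrin; 2 decylmagnesium bromide
Product: 3 (2R)-1-chlorotridecan-2-ol
Conditions: CuI (10 mol %), THF, −40 to 0 °C; aq. NH4Cl
Reagents that add atoms: none
Why: Copper-catalysed Grignard opening of the epoxide at its unsubstituted terminus (SN2) should leave the stereocentre of 1 untouched; no new stereocentre is formed.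

**Step 2**
Reactants: 3 (2R)-1-chlorotridecan-2-ol
Product: 5 (4R)-pentadec-1-yn-4-ol, via (2R)-2-undecyloxirane 4 (not isolated)
Conditions: LiC≡CH·H2NCH2CH2NH2 (3 equiv), DMSO, 0 °C to rt
Reagents that add atoms: lithium acetylide ethylenediamine complex, [Li]C#C.NCCN
Why: The first equivalent of acetylide closes the chlorohydrin to epoxide 4 (intramolecular Williamson displacement) and the second opens 4 at its CH2 terminus (SN2 epoxide alkynylation), so the (R) centre is carried over unchanged.

**Step 3**
Reactants: 5 (4R)-pentadec-1-yn-4-ol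
Product: 6 (4R)-pentadec-1-yn-4-yl acetate
Conditions: Ac2O, pyridine, DMAP (cat.), CH2Cl2, 0 °C to rt
Reagents that add atoms: acetic anhydride, CC(=O)OC(C)=O
Why: DMAP-catalysed O-acetylation masks the hydroxyl against dehydrogenative silylation in step 4; no stereocentre is touched.

**Step 4**
Reactants: 6 (4R)-pentadec-1-yn-4-yl acetate
Product: 7 (2Z,4R)-2-{[dimethyl(phenyl)silyl]methylidene}-1-oxopentadecan-4-yl acetate
Conditions: Me2PhSiH (1.2 equiv), CO (20 atm), Rh4(CO)12 (1 mol %), Et3N, toluene, 90 °C
Reagents that add atoms: dimethylphenylsilane, C[SiH](C)c1ccccc1; carbon monoxide, [C-]#[O+]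
Why: Rhodium-catalysed silylformylation of a terminal alkyne should add silicon to the terminal carbon and the formyl group to the internal carbon in a syn fashion, which gives the (Z)-β-silyl enal; no stereocentre is formed and the alkene geometry follows from the syn addition.

**Step 5**
Reactants: 7 (2Z,4R)-2-{[dimethyl(phenyl)silyl]methylidene}-1-oxopentadecan-4-yl acetate; 8 methyl propiolate
Product: 9 methyl (4R,5Z,7R)-7-acetoxy-5-{[dimethyl(phenyl)silyl]methylidene}-4-hydroxyoctadec-2-ynoate
Conditions: 8 (3 equiv), Me2Zn (3 equiv), (R,R)-ProPhenol (10 mol %), toluene, 4 °C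
Reagents that add atoms: none
Why: Catalytic enantioselective alkynylation of an enal (dinuclear zinc–ProPhenol catalyst, 1,2-addition of the alkynylzinc): the ligand should direct the alkynyl group to the Re face of the aldehyde, which sets the carbinol centre (4R in 9, the later ring C6).

**Step 6**
Reactants: 9 methyl (4R,5Z,7R)-7-acetoxy-5-{[dimethyl(phenyl)silyl]methylidene}-4-hydroxyoctadec-2-ynoate
Product: 11 (1Z,4R)-1-[dimethyl(phenyl)silyl]-2-[(2S)-3-methoxy-5-oxo-2,5-dihydrofuran-2-yl]pentadec-1-en-4-yl acetate, via open-chain β-methoxy enoate 10 (not isolated)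
Conditions: NaOMe (0.1 equiv), MeOH, 0 °C, short reaction time; AcOH quench
Reagents that add atoms: methanol, CO
Why: Oxa-Michael addition of methoxide to the ynoate should place OMe on the β-carbon, and the γ-hydroxyl then lactonises onto the ester (tetronate formation), which locks the enol ether geometry in a ring; the carbinol centre is not touched (its descriptor changes from R to S only because the priorities change).

**Step 7**
Reactants: 11 (1Z,4R)-1-[dimethyl(phenyl)silyl]-2-[(2S)-3-methoxy-5-oxo-2,5-dihydrofuran-2-yl]pentadec-1-en-4-yl acetate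
Product: 12 (1Z,4R)-1-iodo-2-[(2S)-3-methoxy-5-oxo-2,5-dihydrofuran-2-yl]pentadec-1-en-4-yl acetate
Conditions: N-iodosuccinimide (1.3 equiv), (CF3)2CHOH, 0 °C
Reagents that add atoms: N-iodosuccinimide, O=C1CCC(=O)N1I
Why: Iododesilylation of an alkenylsilane (ipso substitution through the β-silyl cation) in hexafluoroisopropanol should proceed with retention of alkene geometry, so iodine ends cis to the lactone-bearing carbon; no stereocentre is formed.

**Step 8**
Reactants: 12 (1Z,4R)-1-iodo-2-[(2S)-3-methoxy-5-oxo-2,5-dihydrofuran-2-yl]pentadec-1-en-4-yl acetate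
Product: 14 (2E,4S,5Z,7R)-5-(iodomethylidene)-3-methoxy-1-[methoxy(methyl)amino]-1-oxooctadec-2-ene-4,7-diyl diacetate, via diol amide 13 (not isolated)
Conditions: Me3Al (6 equiv), MeNHOMe·HCl (6 equiv), CH2Cl2, 0 °C to rt; then pyridine, Ac2O (excess), DMAP, 0 °C, same pot
Reagents that add atoms: N,O-dimethylhydroxylamine hydrochloride, CNOC.Cl; acetic anhydride, CC(=O)OC(C)=O
Why: Aluminium amide aminolysis (Weinreb amide formation) should open the lactone at its acyl carbon without touching the stereocentre or the alkene geometry and also cleaves the side-chain acetate; acetylating the aluminium alkoxides in the same pot installs both target acetates and blocks relactonisation.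

**Step 9**
Reactants: 14 (2E,4S,5Z,7R)-5-(iodomethylidene)-3-methoxy-1-[methoxy(methyl)amino]-1-oxooctadec-2-ene-4,7-diyl diacetate
Product: 15 (2E,4S,5Z,7R)-5-(iodomethylidene)-3-methoxy-1-oxooctadec-2-ene-4,7-diyl diacetate
Conditions: Cp2Zr(H)Cl (2 equiv), THF, rt; aqueous work-up
Reagents that add atoms: none
Why: Cp2Zr(H)Cl should reduce the tertiary N-methoxy-N-methylamide to the aldehyde through a stable zirconated hemiaminal (amide hydrozirconation) and leave acetates, enol ether and alkenyl iodide untouched; no stereocentre is formed.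

**Step 10**
Reactants: 15 (2E,4S,5Z,7R)-5-(iodomethylidene)-3-methoxy-1-oxooctadec-2-ene-4,7-diyl diacetate
Product: 16 (1S,4S)-2-[(2R)-2-acetoxytridecyl]-4-hydroxy-6-methoxycyclohexa-2,5-dien-1-yl acetate (target)
Conditions: CrCl2 (8 equiv), NiCl2 (0.1 equiv), degassed DMSO/THF, 0.005 M, slow addition, rt; aqueous potassium sodium tartrate work-up at pH 7
Reagents that add atoms: none
Why: Zerovalent nickel (from NiCl2 and CrCl2) inserts into the alkenyl C–I bond, the alkenyl group passes to trivalent chromium, and the alkenylchromium adds 1,2 to the aldehyde; the closest known reaction type is the intramolecular Nozaki–Hiyama–Kishi alkenyl iodide–aldehyde coupling used to close carbocycles. The ring should close between alkenyl carbon C2 and aldehyde carbon C3 in a 6-exo-trig mode, because the Z iodoalkene and the E methoxy enal hold these two termini next to each other. The new centre C3 is controlled by the existing centre C6: A(1,2) strain with the side chain on C1 and the methoxy group on C5 should hold the C6 acetate pseudoaxial in the boat-like transition state, and the chromium-bound aldehyde oxygen takes the pseudoequatorial site, which puts the new hydroxyl trans to the acetate (3S on the ring numbering used here). The step needs chemoselectivity for the aldehyde over two acetates and 1,2- over conjugate addition, which the organochromium reagent provides, and it needs both alkene geometries to stay fixed, which the retentive nickel-to-chromium transfer secures. The chromium alkoxide is released on neutral work-up, so the acid- and base-sensitive bis-allylic dienol is not exposed to conditions that would aromatise it.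

**Compound list**
1 | (R)-epichlorohydrin, (2R)-2-(chloromethyl)oxirane | ClC[C@H]1CO1 | starting material
2 | decylmagnesium bromide | CCCCCCCCCC[Mg]Br | starting material
3 | (2R)-1-chlorotridecan-2-ol | ClC[C@H](O)CCCCCCCCCCC | intermediate
4 | (2R)-2-undecyloxirane | CCCCCCCCCCC[C@@H]1CO1 | intermediate
5 | (4R)-pentadec-1-yn-4-ol | C#CC[C@H](O)CCCCCCCCCCC | intermediate
6 | (4R)-pentadec-1-yn-4-yl acetate | C#CC[C@H](OC(C)=O)CCCCCCCCCCC | intermediate
7 | (2Z,4R)-2-{[dimethyl(phenyl)silyl]methylidene}-1-oxopentadecan-4-yl acetate | O=C/C(=C\[Si](C)(C)c1ccccc1)C[C@H](OC(C)=O)CCCCCCCCCCC | intermediate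
8 | methyl propiolate (methyl prop-2-ynoate) | COC(=O)C#C | starting material
9 | methyl (4R,5Z,7R)-7-acetoxy-5-{[dimethyl(phenyl)silyl]methylidene}-4-hydroxyoctadec-2-ynoate | COC(=O)C#C[C@@H](O)/C(=C\[Si](C)(C)c1ccccc1)C[C@H](OC(C)=O)CCCCCCCCCCC | intermediate
10 | methyl (2E,4S,5Z,7R)-7-acetoxy-5-{[dimethyl(phenyl)silyl]methylidene}-4-hydroxy-3-methoxyoctadec-2-enoate | COC(=O)/C=C(OC)\[C@@H](O)/C(=C\[Si](C)(C)c1ccccc1)C[C@H](OC(C)=O)CCCCCCCCCCC | intermediate
11 | (1Z,4R)-1-[dimethyl(phenyl)silyl]-2-[(2S)-3-methoxy-5-oxo-2,5-dihydrofuran-2-yl]pentadec-1-en-4-yl acetate | O=C1C=C(OC)[C@@H](O1)/C(=C\[Si](C)(C)c1ccccc1)C[C@H](OC(C)=O)CCCCCCCCCCC | intermediate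
12 | (1Z,4R)-1-iodo-2-[(2S)-3-methoxy-5-oxo-2,5-dihydrofuran-2-yl]pentadec-1-en-4-yl acetate | O=C1C=C(OC)[C@@H](O1)/C(=C\I)C[C@H](OC(C)=O)CCCCCCCCCCC | intermediate
13 | (2E,4S,5Z,7R)-4,7-dihydroxy-5-(iodomethylidene)-N,3-dimethoxy-N-methyloctadec-2-enamide | CON(C)C(=O)/C=C(OC)\[C@@H](O)/C(=C\I)C[C@H](O)CCCCCCCCCCC | intermediate
14 | (2E,4S,5Z,7R)-5-(iodomethylidene)-3-methoxy-1-[methoxy(methyl)amino]-1-oxooctadec-2-ene-4,7-diyl diacetate | CON(C)C(=O)/C=C(OC)\[C@@H](OC(C)=O)/C(=C\I)C[C@H](OC(C)=O)CCCCCCCCCCC | intermediate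
15 | (2E,4S,5Z,7R)-5-(iodomethylidene)-3-methoxy-1-oxooctadec-2-ene-4,7-diyl diacetate | O=C/C=C(OC)\[C@@H](OC(C)=O)/C(=C\I)C[C@H](OC(C)=O)CCCCCCCCCCC | intermediate
16 | (1S,4S)-2-[(2R)-2-acetoxytridecyl]-4-hydroxy-6-methoxycyclohexa-2,5-dien-1-yl acetate | CCCCCCCCCCC[C@H](CC1=C[C@H](O)C=C(OC)[C@H]1OC(C)=O)OC(C)=O | target

**Total step count:** 10
**Longest linear sequence:** 10 steps (from 1; 2 and 8 enter as commercial materials)

**Steps most likely to fail**

Step 10 – poor facial selectivity at C3 in the ring closure, or aromatisation of the dienol during the coupling. The fallback sets C3 by reagent control before the ring exists and closes the same ring at the C1=C2 alkene by metathesis. It sets out from 11: protodesilylation (CF3CO2H, CH2Cl2, 0 °C) should give the methylidene tetronate F1; the conditions of step 8 then lead through the diol amide F2 (not isolated) to the diacetate amide F3, and Cp2Zr(H)Cl gives the enal F4. A ligand-controlled Ni/Cr vinylation (vinyl bromide, CrCl2, NiCl2, chiral sulfonamide ligand chosen for the 3S carbinol) should give the triene F5, and ring-closing metathesis of its vinyl group with the 1,1-disubstituted alkene (second-generation Grubbs catalyst, CH2Cl2, 40 °C) comes back to the route at 16.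

Step 8 – relactonisation of the opened hydroxy amide before it is acetylated, or attack of the amine at the methoxy-bearing carbon instead of the lactone carbonyl. The fallback takes the lactone to the aldehyde through the alcohol oxidation level. It sets out from 12: i-Bu2AlH (excess, CH2Cl2, −78 to 0 °C) should reduce lactone and acetate to the triol F6; Ac2O/pyridine/DMAP gives the triacetate F7; Candida antarctica lipase B (phosphate buffer pH 7, acetone) should hydrolyse only the primary allylic acetate to the allylic alcohol F8; oxidation with Dess–Martin periodinane/NaHCO3 comes back to the route at 15.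

Step 6 – loss of configuration at the lactone carbinol carbon under methoxide, or base-induced isomerisation of the γ-hydroxy ynoate before conjugate addition. The fallback separates the basic conjugate addition from the lactonisation. It sets out from 9: silylation (t-BuMe2SiCl, imidazole, DMF) gives the silyl ether F9; NaOMe/MeOH at 0 °C should add methanol to give the β-methoxy enoate F10, which cannot lactonise; HF·pyridine (THF, 0 °C) removes the silyl group and the freed hydroxyl lactonises under these acidic conditions (which also equilibrate the push-pull alkene geometry), coming back to the route at 11.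

**Further compounds**
F1 | step 10 | (4R)-2-[(2S)-3-methoxy-5-oxo-2,5-dihydrofuran-2-yl]pentadec-1-en-4-yl acetate | O=C1C=C(OC)[C@@H](O1)C(=C)C[C@H](OC(C)=O)CCCCCCCCCCC
F2 | step 10 | (2E,4S,7R)-4,7-dihydroxy-N,3-dimethoxy-N-methyl-5-methylideneoctadec-2-enamide | CON(C)C(=O)/C=C(OC)\[C@@H](O)C(=C)C[C@H](O)CCCCCCCCCCC
F3 | step 10 | (2E,4S,7R)-3-methoxy-1-[methoxy(methyl)amino]-5-methylidene-1-oxooctadec-2-ene-4,7-diyl diacetate | CON(C)C(=O)/C=C(OC)\[C@@H](OC(C)=O)C(=C)C[C@H](OC(C)=O)CCCCCCCCCCC
F4 | step 10 | (2E,4S,7R)-3-methoxy-5-methylidene-1-oxooctadec-2-ene-4,7-diyl diacetate | O=C/C=C(OC)\[C@@H](OC(C)=O)C(=C)C[C@H](OC(C)=O)CCCCCCCCCCC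
F5 | step 10 | (3S,4E,6S,9R)-3-hydroxy-5-methoxy-7-methylideneicosa-1,4-diene-6,9-diyl diacetate | C=C[C@H](O)/C=C(OC)\[C@@H](OC(C)=O)C(=C)C[C@H](OC(C)=O)CCCCCCCCCCC
F6 | step 8 | (2E,4S,5Z,7R)-5-(iodomethylidene)-3-methoxyoctadec-2-ene-1,4,7-triol | OC/C=C(OC)\[C@@H](O)/C(=C\I)C[C@H](O)CCCCCCCCCCC
F7 | step 8 | (2E,4S,5Z,7R)-5-(iodomethylidene)-3-methoxyoctadec-2-ene-1,4,7-triyl triacetate | CC(=O)OC/C=C(OC)\[C@@H](OC(C)=O)/C(=C\I)C[C@H](OC(C)=O)CCCCCCCCCCC
F8 | step 8 | (2E,4S,5Z,7R)-1-hydroxy-5-(iodomethylidene)-3-methoxyoctadec-2-ene-4,7-diyl diacetate | OC/C=C(OC)\[C@@H](OC(C)=O)/C(=C\I)C[C@H](OC(C)=O)CCCCCCCCCCC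
F9 | step 6 | methyl (4R,5Z,7R)-7-acetoxy-4-{[tert-butyl(dimethyl)silyl]oxy}-5-{[dimethyl(phenyl)silyl]methylidene}octadec-2-ynoate | COC(=O)C#C[C@@H](O[Si](C)(C)C(C)(C)C)/C(=C\[Si](C)(C)c1ccccc1)C[C@H](OC(C)=O)CCCCCCCCCCC
F10 | step 6 | methyl (2E,4S,5Z,7R)-7-acetoxy-4-{[tert-butyl(dimethyl)silyl]oxy}-5-{[dimethyl(phenyl)silyl]methylidene}-3-methoxyoctadec-2-enoate | COC(=O)/C=C(OC)\[C@@H](O[Si](C)(C)C(C)(C)C)/C(=C\[Si](C)(C)c1ccccc1)C[C@H](OC(C)=O)CCCCCCCCCCC
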